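**Abbreviations and numbering.** Chroman numbering is used throughout (O1, C2, C3, C4, C4a, C5–C8, C8a; ring B positions primed). SEM = 2-(trimethylsilyl)ethoxymethyl; TBS = tert-butyldimethylsilyl; Ar = 2,5-bis(3-methylbut-2-enyl)-3,4-bis(SEM-oxy)phenyl.

## The problem

The target 22 is a 2-arylchroman in which phenolic ring A is fused to the dihydropyran ring C, and ring C carries ring B at C2, a benzylic ether carbon and the only stereocentre (S). Because no second stereocentre exists to relay configuration, C2 has to be set by a reagent or catalyst and afterwards kept away from any condition that ionises the C2–O bond. Both arenes are fully decorated: ring A carries 7-OH and a 1,1-dimethylallyl group at C6, and ring B is a catechol flanked by prenyl groups at C2′ and C5′, so three five-carbon units must be placed among several similar nucleophilic positions. The molecule is fragile: the catechol oxidises easily, the ortho-prenyl and ortho-(1,1-dimethylallyl) phenols cyclise under acid, and the three alkenes rule out hydrogenolysis and electrophilic oxidants. The C2–O1 bond is para-hydroxybenzylic with respect to the C4′ hydroxyl and can open to a quinone methide under acid or hot base, which would racemise C2. The feature that makes the key step possible is that ring A is a para-alkylphenol: 7-OH is para to C4a, and O1 sits on C8a, meta to that hydroxyl. Oxidation at C4a therefore turns ring A into a 4-hydroxycyclohexa-2,5-dienone in which C8a is an enone β-carbon six atoms from the C2 oxygen, while the other β-carbon, C5, is marked off by the bulky group on its neighbour C6.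

## Retrosynthesis

**22 from 21.** The two catechol O–C bonds are cut last. The catechol must stay masked through organolithium chemistry, carbonate, trivalent iodine and buffered HF. SEM acetals tolerate all of these and can be removed by fluoride without acid. The forward step must free the two catechol hydroxyls without opening the benzylic ether.

**21 from 19 (through 20).** The C8a–O1 bond is cut and water is added back across C4a/C8a, giving the para-quinol 19. Cutting O1–C2 instead would mean substitution at the ionisable stereocentre. An aryl C–O coupling would need a halogen at C8a and a transition metal near several alkenes. The chosen cut uses the oxygen already on C2 as the nucleophile and never touches the stereocentre. Precursor 19 has no ring C. The forward reaction must add at C8a and not C5, and must lose water towards C8a.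

**19 from 18 and 17.** The C4a–O bond is removed, leading back to the para-alkylphenol 17. The C2 oxygen must be silylated (18) during the oxidation, because a free hydroxyl three carbons from C4a would close a five-membered spiro ether. The forward steps are oxidation by PhI(OAc)2 with water capture at the para carbon, then buffered fluoride.

**17 from 16, 15 and 14.** Two protecting-group moves (silylation of the carbinol in 15, selective release of the ring A phenol from 16) precede the cut of the C2–H bond. Asymmetric transfer hydrogenation of the aryl alkyl ketone 14 sets C2. This is preferred over asymmetric addition of a hindered ring B nucleophile to an aldehyde, because aryl alkyl ketones are the best-behaved substrates for this reduction.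

**14 from 6 and 12 (through 13).** The C2–C1′ bond is cut between two fragments of similar size. Aryllithium 13, from bromide 12, acylates the Weinreb amide 6, which stops at the ketone.

**6 from 5, 4, 3, 1 and 2.** The C6–C(quaternary) bond is traced to an aromatic Claisen rearrangement of the prenyl ether 3. In a para-substituted phenyl ether both ortho carbons are equivalent and the para carbon is blocked, so no C6/C8 question arises. Ether 3 comes from ester 1 and prenyl bromide 2. Silylation (5) and amide formation (6) follow the rearrangement product 4.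

**12 from 11, 10, 9, 7 and 8.** The two prenyl termini are made by cross-metathesis of the diallyl compound 11. Its two aryl–CH2 bonds come from a double Claisen rearrangement of the bis(allyl) ether 9, made from 4-bromocatechol 7 and two equivalents of allyl bromide 8, via catechol 10. Each allyloxy group in 9 has one free ortho carbon only, so the bromine fixes the pattern. Allyl ethers are used because tertiary allyl or propargyl ethers of a catechol are much harder to make twice.

## Roads not taken

Alternative 1: The O1–C2 bond is cut. A chiral phosphoric acid would ionise a racemic ring B carbinol to its para-quinone methide, and the C8a phenol would add in 1,6 fashion to give A1, (S)-2-(3,4-dihydroxyphenyl)-7-(prenyloxy)chroman.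
- Merits: ring C and the stereocentre arise in one catalytic, stereoconvergent event, with no separate reduction.
- Weak points: A1 carries none of the three carbon-linked five-carbon units. A diprenylated catechol would not tolerate the acid, and an ortho-prenyl group would twist the quinone methide, so the prenyl groups must come afterwards. Two C-prenylations of a free catechol at C2′ and C5′ have no directing control (C6′ competes, C2′ is the most hindered site). The Claisen shift from O7 must choose C6 over C8, and C8, between two oxygens, is usually favoured. Heating a 4′-hydroxyflavan can reopen the quinone methide and erode the configuration.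
- Comparison: this road is better in step economy for ring closure plus stereocentre. The chosen plan sets against it regiochemical certainty (all five-carbon units placed before ring closure) and a stereocentre that is never exposed to ionising conditions until the final step.

Alternative 2: Ring A is built de novo by cutting C4a–C5 and C7–C8. With KOtBu, a methyl ketone would add through its internal α-carbon to an α-(1,1-dimethylallyl)acrylate, and the methyl carbon would then condense on the ester (Michael–Dieckmann) to give the cyclohexane-1,3-dione A2.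
- Merits: ring A substituents are placed by construction, and the silylated C2 stereocentre can be carried in.
- Weak points: the Michael addition must go through the more substituted enolate while the methyl enolate competes. A2 must be dehydrogenated to a resorcinol in the presence of three electron-rich alkenes. Ring C then has to be closed by substitution at C2, which risks ionisation of a para-alkoxybenzylic carbinol. The sequence is longer.
- Comparison: this road is at least as good in the unambiguous placement of ring A substituents. The chosen plan reaches the same certainty through symmetry, aromatises by dehydration (which the alkenes tolerate) instead of oxidation, and keeps the C2–O bond intact.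

Alternative 3: C4–C4a and C8a–O1 are cut. Pd(OAc)2, a phosphine and norbornene (Catellani-type) would alkylate the C–H ortho to iodine with a primary bromide and then couple the ipso carbon with the secondary alkoxide, giving A3, (S)-7-(prenyloxy)-2-Ar-chroman.
- Merits: two bonds and ring C in one convergent step, ring B arrives complete, and there is no redox detour on ring A.
- Weak points: a secondary alkoxide with β-hydrogens on palladium can undergo β-hydride elimination. The iodoarene has two free ortho positions. Zerovalent palladium can ionise the aryl prenyl ether. The C6 versus C8 Claisen problem of Alternative 1 remains after A3.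
- Comparison: this road is more convergent and shorter on paper. The chosen plan accepts more steps for a ring closure without palladium near allylic ethers and for a C6 substituent fixed at the outset.

Key step: step 15

## Route

Remark: C4a in 18 and 19 and the ring-fusion carbons of 20 form as epimer mixtures; this is accepted because these centres become sp2 in 21.

Step 1
Reactants: 1 methyl 3-(4-hydroxyphenyl)propanoate; 2 1-bromo-3-methylbut-2-ene (prenyl bromide)
Product: 3 methyl 3-[4-(3-methylbut-2-enyloxy)phenyl]propanoate
Conditions: K2CO3, acetone, 56 °C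
Reagents that add atoms: none
Why: Williamson ether synthesis; the phenoxide should attack the primary allylic bromide at oxygen in acetone, and the ester is inert to carbonate.

Step 2
Reactants: 3 methyl 3-[4-(3-methylbut-2-enyloxy)phenyl]propanoate
Product: 4 methyl 3-[4-hydroxy-3-(2-methylbut-3-en-2-yl)phenyl]propanoate
Conditions: PhNEt2, 195 °C, argon
Reagents that add atoms: none
Why: Aromatic Claisen rearrangement; the [3,3] shift joins the ortho carbon to the dimethyl-substituted terminus, giving the 1,1-dimethylallyl group, and tautomerisation restores the phenol. Both ortho carbons are equivalent and the para carbon is blocked, so one regioisomer is expected.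

Step 3
Reactants: 4 methyl 3-[4-hydroxy-3-(2-methylbut-3-en-2-yl)phenyl]propanoate
Product: 5 methyl 3-[4-(tert-butyldimethylsilyloxy)-3-(2-methylbut-3-en-2-yl)phenyl]propanoate
Conditions: TBSCl, imidazole, DMF, 40 °C
Reagents that add atoms: tert-butyldimethylsilyl chloride, CC(C)(C)[Si](C)(C)Cl
Why: Imidazole-mediated silylation of a phenol; the aryl silyl ether tolerates organomagnesium and organolithium reagents and can later be cleaved by carbonate without affecting an alkyl silyl ether.

Step 4
Reactants: 5 methyl 3-[4-(tert-butyldimethylsilyloxy)-3-(2-methylbut-3-en-2-yl)phenyl]propanoate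
Product: 6 3-[4-(tert-butyldimethylsilyloxy)-3-(2-methylbut-3-en-2-yl)phenyl]-N-methoxy-N-methylpropanamide
Conditions: MeNH(OMe)·HCl, i-PrMgCl, THF, −20 to 0 °C
Reagents that add atoms: N,O-dimethylhydroxylamine hydrochloride, CNOC.Cl
Why: Weinreb amide formation by aminolysis of the methyl ester with the chloromagnesium amide; the amide allows acyl substitution to stop at the ketone in step 9.

Step 5
Reactants: 7 4-bromobenzene-1,2-diol (4-bromocatechol); 8 3-bromoprop-1-ene (allyl bromide)
Product: 9 4-bromo-1,2-bis(prop-2-enyloxy)benzene
Conditions: allyl bromide (2.4 equiv in all), K2CO3 (3 equiv), DMF, 60 °C, argon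
Reagents that add atoms: 3-bromoprop-1-ene (second equivalent of allyl bromide 8), C=CCBr
Why: Double Williamson etherification; each of the two phenoxide oxygens takes one allyl group from the reactive primary allylic bromide, so two equivalents of 8 end up in 9.

Step 6
Reactants: 9 4-bromo-1,2-bis(prop-2-enyloxy)benzene
Product: 10 4-bromo-3,6-di(prop-2-enyl)benzene-1,2-diol
Conditions: PhNEt2, 190 °C, argon
Reagents that add atoms: none
Why: Double aromatic Claisen rearrangement; each allyloxy group has one hydrogen-bearing ortho carbon only (C6 for O1, C3 for O2), so the bromine dictates the pattern. The ortho dienones carry hydrogen and should tautomerise faster than they undergo a Cope shift to the para position.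

Step 7
Reactants: 10 4-bromo-3,6-di(prop-2-enyl)benzene-1,2-diol
Product: 11 1-bromo-2,5-di(prop-2-enyl)-3,4-bis{[2-(trimethylsilyl)ethoxy]methoxy}benzene
Conditions: NaH (2.4 equiv), SEMCl (2.4 equiv), DMF, 0 °C to rt, argon
Reagents that add atoms: 2-(trimethylsilyl)ethoxymethyl chloride, C[Si](C)(C)CCOCCl
Why: O-alkylation of both catecholate oxygens with a chloromethyl ether (two equivalents are incorporated); the SEM acetals withstand organolithium reagents, carbonate, PhI(OAc)2 and buffered HF and are removable by fluoride.

Step 8
Reactants: 11 1-bromo-2,5-di(prop-2-enyl)-3,4-bis{[2-(trimethylsilyl)ethoxy]methoxy}benzene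
Product: 12 1-bromo-2,5-bis(3-methylbut-2-enyl)-3,4-bis{[2-(trimethylsilyl)ethoxy]methoxy}benzene
Conditions: RuCl2(H2IMes)(PCy3)(=CHPh) (second-generation Grubbs catalyst, 5 mol%), 2-methylbut-2-ene (excess)/CH2Cl2, 35 °C
Reagents that add atoms: 2-methylbut-2-ene, CC=C(C)C
Why: Olefin cross-metathesis of terminal allyl groups with excess 2-methylbut-2-ene, a standard allyl-to-prenyl conversion driven by loss of propene; the aryl bromide and the acetals are inert to the ruthenium carbene.

Step 9
Reactants: 12 1-bromo-2,5-bis(3-methylbut-2-enyl)-3,4-bis{[2-(trimethylsilyl)ethoxy]methoxy}benzene; 6 3-[4-(tert-butyldimethylsilyloxy)-3-(2-methylbut-3-en-2-yl)phenyl]-N-methoxy-N-methylpropanamide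
Product: 14 1-Ar-3-[4-(tert-butyldimethylsilyloxy)-3-(2-methylbut-3-en-2-yl)phenyl]propan-1-one, via aryllithium 13 (not isolated)
Conditions: t-BuLi (2 equiv), THF, −78 °C; then 6, −78 to 0 °C; aq NH4Cl
Reagents that add atoms: none
Why: Bromine–lithium exchange followed by acyl substitution on the Weinreb amide; the chelated tetrahedral intermediate should persist until the quench, so the ketone forms without over-addition. Lithium sits meta and para to the acetal oxygens, so no anionic migration is expected at −78 °C.

Step 10
Reactants: 14 1-Ar-3-[4-(tert-butyldimethylsilyloxy)-3-(2-methylbut-3-en-2-yl)phenyl]propan-1-one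
Product: 15 (1S)-1-Ar-3-[4-(tert-butyldimethylsilyloxy)-3-(2-methylbut-3-en-2-yl)phenyl]propan-1-ol
Conditions: RuCl[(S,S)-TsDPEN](p-cymene) (2 mol%), HCO2H/Et3N (5:2), EtOAc, 35 °C
Reagents that add atoms: none
Why: Noyori–Ikariya asymmetric transfer hydrogenation of an aryl alkyl ketone; the (S,S) catalyst places the aryl group against the η6-arene and delivers hydride to the face that gives the S carbinol, as with acetophenone-type substrates. The outer-sphere hydride transfer leaves C=C bonds untouched.

Step 11
Reactants: 15 (1S)-1-Ar-3-[4-(tert-butyldimethylsilyloxy)-3-(2-methylbut-3-en-2-yl)phenyl]propan-1-ol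
Product: 16 tert-butyl{(1S)-1-Ar-3-[4-(tert-butyldimethylsilyloxy)-3-(2-methylbut-3-en-2-yl)phenyl]propoxy}dimethylsilane
Conditions: TBSCl, imidazole, DMAP (cat.), DMF, 40 °C
Reagents that add atoms: tert-butyldimethylsilyl chloride, CC(C)(C)[Si](C)(C)Cl
Why: Silylation of the secondary alcohol with the chloride (not the triflate, which could attack the SEM acetals); this masks the oxygen that would otherwise attack C4a in step 13. The configuration is unaffected.

Step 12
Reactants: 16 tert-butyl{(1S)-1-Ar-3-[4-(tert-butyldimethylsilyloxy)-3-(2-methylbut-3-en-2-yl)phenyl]propoxy}dimethylsilane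
Product: 17 4-[(3S)-3-Ar-3-(tert-butyldimethylsilyloxy)propyl]-2-(2-methylbut-3-en-2-yl)phenol
Conditions: K2CO3 (0.3 equiv), MeOH/THF, rt to 40 °C
Reagents that add atoms: none
Why: Selective methanolysis of an aryl silyl ether; phenoxide is the better leaving group at silicon, so the alkyl TBS ether and the SEM acetals should remain.

Step 13
Reactants: 17 4-[(3S)-3-Ar-3-(tert-butyldimethylsilyloxy)propyl]-2-(2-methylbut-3-en-2-yl)phenol
Product: 18 4-[(3S)-3-Ar-3-(tert-butyldimethylsilyloxy)propyl]-4-hydroxy-2-(2-methylbut-3-en-2-yl)cyclohexa-2,5-dien-1-one (both C4a epimers)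
Conditions: PhI(OAc)2, MeCN/H2O (2:1), 0 °C
Reagents that add atoms: water, O
Why: Oxidative dearomatisation of a para-alkylphenol by a trivalent iodine reagent; water captures the activated ring at the para carbon to give the para-quinol. The bulky ortho substituent disfavours ortho capture, and the silylated tether oxygen and the high water concentration should suppress internal capture.

Step 14
Reactants: 18 4-[(3S)-3-Ar-3-(tert-butyldimethylsilyloxy)propyl]-4-hydroxy-2-(2-methylbut-3-en-2-yl)cyclohexa-2,5-dien-1-one
Product: 19 4-hydroxy-4-[(3S)-3-Ar-3-hydroxypropyl]-2-(2-methylbut-3-en-2-yl)cyclohexa-2,5-dien-1-one (both C4a epimers)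
Conditions: HF·pyridine, pyridine, THF, 0 °C to rt
Reagents that add atoms: none
Why: Buffered fluoride desilylation of the alkyl silyl ether; the SEM acetals, the dienone and the tertiary alcohol should survive, and with no base present the alcohol can be isolated before ring closure.

Step 15
Reactants: 19 4-hydroxy-4-[(3S)-3-Ar-3-hydroxypropyl]-2-(2-methylbut-3-en-2-yl)cyclohexa-2,5-dien-1-one
Product: 21 (2S)-2-Ar-6-(2-methylbut-3-en-2-yl)chroman-7-ol, via cis-fused oxa-Michael adduct 20 (not isolated)
Conditions: DBU (0.2 equiv), THF, 0 °C to rt; then Burgess reagent (Et3N+SO2N−CO2Me), 50 °C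
Reagents that add atoms: none
Why: DBU generates the C2 alkoxide of 19, which adds to C8a, the β-carbon of the unsubstituted enone, in a 6-exo-trig oxa-Michael addition that forms the C8a–O1 bond and ring C and gives the cis-fused hydroxy ketone 20. The closest known reactions are the intramolecular oxa-Michael addition of tethered alcohols to 4,4-disubstituted cyclohexa-2,5-dienones and the dehydrative rearomatisation of conjugate adducts of para-quinols to meta-substituted phenols. The step needs site selectivity between the two β-carbons: C5 is shielded by the quaternary carbon on the neighbouring C6 and belongs to the less electrophilic α-substituted enone, and since the addition is reversible under base the adduct that keeps the more substituted enone should accumulate. The Burgess reagent then converts the tertiary C4a hydroxyl into a sulfamate; in the cis-fused adduct the C8a hydrogen is syn to it, so syn elimination across C4a–C8a gives the cyclohexa-2,4-dienone tautomer, which enolises at once to the phenol, aromatisation being the driving force. No new stereocentre remains: C2 keeps its S configuration because its C–O bond is never broken, and C4a and C8a of 20 are transient, so both epimers of 19 converge on 21. The conditions contain neither acid nor oxidant, so the SEM acetals, the prenyl and 1,1-dimethylallyl groups and the benzylic ether are not at risk.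

Step 16
Reactants: 21 (2S)-2-Ar-6-(2-methylbut-3-en-2-yl)chroman-7-ol
Product: 22 4-[(2S)-7-hydroxy-6-(2-methylbut-3-en-2-yl)chroman-2-yl]-3,6-bis(3-methylbut-2-enyl)benzene-1,2-diol
Conditions: TBAF, ethylenediamine, DMF, 45–60 °C, degassed; aq NH4Cl
Reagents that add atoms: none
Why: Fluoride-induced fragmentation of the SEM acetals; attack at silicon releases fluorotrimethylsilane, ethene, formaldehyde and the phenoxide. Ethylenediamine traps formaldehyde so the electron-rich rings are not hydroxymethylated. No acid is used, so the prenylated phenols should not cyclise.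

## Compound list

1 | methyl 3-(4-hydroxyphenyl)propanoate | COC(=O)CCc1ccc(O)cc1 | starting material
2 | 1-bromo-3-methylbut-2-ene (prenyl bromide) | CC(C)=CCBr | starting material
3 | methyl 3-[4-(3-methylbut-2-enyloxy)phenyl]propanoate | COC(=O)CCc1ccc(OCC=C(C)C)cc1 | intermediate
4 | methyl 3-[4-hydroxy-3-(2-methylbut-3-en-2-yl)phenyl]propanoate | COC(=O)CCc1ccc(O)c(C(C)(C)C=C)c1 | intermediate
5 | methyl 3-[4-(tert-butyldimethylsilyloxy)-3-(2-methylbut-3-en-2-yl)phenyl]propanoate | COC(=O)CCc1ccc(O[Si](C)(C)C(C)(C)C)c(C(C)(C)C=C)c1 | intermediate
6 | 3-[4-(tert-butyldimethylsilyloxy)-3-(2-methylbut-3-en-2-yl)phenyl]-N-methoxy-N-methylpropanamide | CON(C)C(=O)CCc1ccc(O[Si](C)(C)C(C)(C)C)c(C(C)(C)C=C)c1 | intermediate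
7 | 4-bromobenzene-1,2-diol (4-bromocatechol) | Oc1ccc(Br)cc1O | starting material
8 | 3-bromoprop-1-ene (allyl bromide) | C=CCBr | starting material
9 | 4-bromo-1,2-bis(prop-2-enyloxy)benzene | C=CCOc1ccc(Br)cc1OCC=C | intermediate
10 | 4-bromo-3,6-di(prop-2-enyl)benzene-1,2-diol | Oc1c(O)c(CC=C)c(Br)cc1CC=C | intermediate
11 | 1-bromo-2,5-di(prop-2-enyl)-3,4-bis(SEM-oxy)benzene | C=CCc1cc(Br)c(CC=C)c(OCOCC[Si](C)(C)C)c1OCOCC[Si](C)(C)C | intermediate
12 | 1-bromo-2,5-bis(3-methylbut-2-enyl)-3,4-bis(SEM-oxy)benzene | CC(C)=CCc1cc(Br)c(CC=C(C)C)c(OCOCC[Si](C)(C)C)c1OCOCC[Si](C)(C)C | intermediate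
13 | [2,5-bis(3-methylbut-2-enyl)-3,4-bis(SEM-oxy)phenyl]lithium (not isolated) | [Li]c1cc(CC=C(C)C)c(OCOCC[Si](C)(C)C)c(OCOCC[Si](C)(C)C)c1CC=C(C)C | intermediate
14 | 1-Ar-3-[4-(TBS-oxy)-3-(2-methylbut-3-en-2-yl)phenyl]propan-1-one | O=C(CCc1ccc(O[Si](C)(C)C(C)(C)C)c(C(C)(C)C=C)c1)c1cc(CC=C(C)C)c(OCOCC[Si](C)(C)C)c(OCOCC[Si](C)(C)C)c1CC=C(C)C | intermediate
15 | (1S)-1-Ar-3-[4-(TBS-oxy)-3-(2-methylbut-3-en-2-yl)phenyl]propan-1-ol | C=CC(C)(C)c1cc(CC[C@H](O)c2cc(CC=C(C)C)c(OCOCC[Si](C)(C)C)c(OCOCC[Si](C)(C)C)c2CC=C(C)C)ccc1O[Si](C)(C)C(C)(C)C | intermediate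
16 | TBS ether of 15 at the (1S) carbinol (bis-silyl ether) | C=CC(C)(C)c1cc(CC[C@H](O[Si](C)(C)C(C)(C)C)c2cc(CC=C(C)C)c(OCOCC[Si](C)(C)C)c(OCOCC[Si](C)(C)C)c2CC=C(C)C)ccc1O[Si](C)(C)C(C)(C)C | intermediate
17 | 4-[(3S)-3-Ar-3-(TBS-oxy)propyl]-2-(2-methylbut-3-en-2-yl)phenol | C=CC(C)(C)c1cc(CC[C@H](O[Si](C)(C)C(C)(C)C)c2cc(CC=C(C)C)c(OCOCC[Si](C)(C)C)c(OCOCC[Si](C)(C)C)c2CC=C(C)C)ccc1O | intermediate
18 | 4-[(3S)-3-Ar-3-(TBS-oxy)propyl]-4-hydroxy-2-(2-methylbut-3-en-2-yl)cyclohexa-2,5-dien-1-one (both C4a epimers) | O=C1C=CC(O)(CC[C@H](O[Si](C)(C)C(C)(C)C)c2cc(CC=C(C)C)c(OCOCC[Si](C)(C)C)c(OCOCC[Si](C)(C)C)c2CC=C(C)C)C=C1C(C)(C)C=C | intermediate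
19 | 4-hydroxy-4-[(3S)-3-Ar-3-hydroxypropyl]-2-(2-methylbut-3-en-2-yl)cyclohexa-2,5-dien-1-one (both C4a epimers) | O=C1C=CC(O)(CC[C@H](O)c2cc(CC=C(C)C)c(OCOCC[Si](C)(C)C)c(OCOCC[Si](C)(C)C)c2CC=C(C)C)C=C1C(C)(C)C=C | intermediate
20 | (2S)-2-Ar-4a-hydroxy-6-(2-methylbut-3-en-2-yl)-2,3,4,4a,8,8a-hexahydrochromen-7-one (cis ring fusion, both series; not isolated) | O=C1CC2O[C@H](c3cc(CC=C(C)C)c(OCOCC[Si](C)(C)C)c(OCOCC[Si](C)(C)C)c3CC=C(C)C)CCC2(O)C=C1C(C)(C)C=C | intermediate
21 | (2S)-2-Ar-6-(2-methylbut-3-en-2-yl)chroman-7-ol | C=CC(C)(C)c1cc2c(cc1O)O[C@H](c1cc(CC=C(C)C)c(OCOCC[Si](C)(C)C)c(OCOCC[Si](C)(C)C)c1CC=C(C)C)CC2 | intermediate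
22 | 4-[(2S)-7-hydroxy-6-(2-methylbut-3-en-2-yl)chroman-2-yl]-3,6-bis(3-methylbut-2-enyl)benzene-1,2-diol | C=CC(C)(C)c1cc2c(cc1O)O[C@H](c1cc(CC=C(C)C)c(O)c(O)c1CC=C(C)C)CC2 | target

## Step count and risk

Total: 16 steps. Longest linear sequence: 12 steps (steps 5–8 or 1–4, then 9–16).

**Step 15 (key step).** The most likely failure is loss of water in the wrong direction or at the wrong time. Elimination from C4a towards C4, or activation of the hydroxyls before ring closure is complete, would open a quinone-methide pathway in which the C2 oxygen is captured in five-ring mode, or would sulfamoylate the secondary alcohol. Addition at C5 is a smaller risk. The fallback sets out from 18 and returns at 21. The tertiary hydroxyl of 18 is acetylated (Ac2O, DMAP, Et3N) to the quinol acetate F1. HF·pyridine gives the hydroxy quinol acetate F2. DBU in THF then closes ring C, and gentle warming removes acetic acid across C4a–C8a from the adduct, after which the dienone enolises to 21. In this variant the leaving group is in place before ring closure and no dehydrating reagent meets a free alcohol, as in the known conversion of conjugate adducts of para-quinol acetates into meta-substituted phenols.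

**Step 13.** The activated ring may be intercepted at C4a by an internal nucleophile (the silyl ether oxygen, with loss of silicon, or the electron-rich C6′ of ring B) or by water at an ortho carbon, giving poor mass balance. The fallback sets out from 17 and returns at 21. Oxidation with PhI(OAc)2 in methanol, where solvent capture is fastest, gives the 4-methoxy dienone F3. HF·pyridine gives the alcohol F4. DBU closes ring C to the 4a-methoxy adduct F5, and catalytic pyridinium p-toluenesulfonate in CH2Cl2 at 0 °C removes methanol to give 21.

**Step 2.** At the required temperature the product phenol may react further: isomerisation of the 1,1-dimethylallyl group through a spirocyclopropane dienone (abnormal Claisen), cyclisation onto the alkene, or loss of the prenyl group. The fallback sets out from 3 and returns at 4. The rearrangement is run in butanoic anhydride/PhNEt2 so that the phenol is acylated as it forms, giving the butanoate F6, which can no longer re-enter the dienone manifold. K2CO3 in methanol then releases 4.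

**Step 6.** The allyl group on O2 may migrate to C5 (through the ipso dienone and a Cope shift) in preference to C3 next to bromine. The fallback sets out from 8 and returns at 11. Benzene-1,2-diol F7 is allylated with two equivalents of 8 to 1,2-bis(prop-2-enyloxy)benzene F8. Rearrangement gives 3,6-di(prop-2-enyl)benzene-1,2-diol F9, where no halogen crowds either ortho carbon. Protection gives the bis-SEM ether F10. Bromination with N-bromosuccinimide in DMF at 0 °C then gives 11: C5 and C6 of F10 are equivalent, and the dialkoxyarene is far more reactive than the monosubstituted alkenes.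

**Step 16.** Once the C4′ oxygen is a free phenoxide in warm basic fluoride, the C2–O1 bond may open to the ring B quinone methide and reclose, eroding the configuration. Air oxidation of the catecholate is a second concern. The fallback sets out from 21 and returns at 22. TMSOTf with 2,2′-bipyridyl in CH2Cl2 at 0 °C exchanges each SEM acetal (and the free 7-OH) for a trimethylsilyl ether through pyridinium intermediates, giving the tris(trimethylsilyl) ether F11 with no phenoxide present. Aqueous work-up hydrolyses F11 to 22.

## Further compounds

F1 | step 15 | 4-acetoxy-4-[(3S)-3-Ar-3-(TBS-oxy)propyl]-2-(2-methylbut-3-en-2-yl)cyclohexa-2,5-dien-1-one | CC(=O)OC1(CC[C@H](O[Si](C)(C)C(C)(C)C)c2cc(CC=C(C)C)c(OCOCC[Si](C)(C)C)c(OCOCC[Si](C)(C)C)c2CC=C(C)C)C=CC(=O)C(C(C)(C)C=C)=C1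
F2 | step 15 | 4-acetoxy-4-[(3S)-3-Ar-3-hydroxypropyl]-2-(2-methylbut-3-en-2-yl)cyclohexa-2,5-dien-1-one | CC(=O)OC1(CC[C@H](O)c2cc(CC=C(C)C)c(OCOCC[Si](C)(C)C)c(OCOCC[Si](C)(C)C)c2CC=C(C)C)C=CC(=O)C(C(C)(C)C=C)=C1
F3 | step 13 | 4-methoxy-4-[(3S)-3-Ar-3-(TBS-oxy)propyl]-2-(2-methylbut-3-en-2-yl)cyclohexa-2,5-dien-1-one | COC1(CC[C@H](O[Si](C)(C)C(C)(C)C)c2cc(CC=C(C)C)c(OCOCC[Si](C)(C)C)c(OCOCC[Si](C)(C)C)c2CC=C(C)C)C=CC(=O)C(C(C)(C)C=C)=C1
F4 | step 13 | 4-methoxy-4-[(3S)-3-Ar-3-hydroxypropyl]-2-(2-methylbut-3-en-2-yl)cyclohexa-2,5-dien-1-one | COC1(CC[C@H](O)c2cc(CC=C(C)C)c(OCOCC[Si](C)(C)C)c(OCOCC[Si](C)(C)C)c2CC=C(C)C)C=CC(=O)C(C(C)(C)C=C)=C1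
F5 | step 13 | (2S)-2-Ar-4a-methoxy-6-(2-methylbut-3-en-2-yl)-2,3,4,4a,8,8a-hexahydrochromen-7-one (cis ring fusion) | O=C1CC2O[C@H](c3cc(CC=C(C)C)c(OCOCC[Si](C)(C)C)c(OCOCC[Si](C)(C)C)c3CC=C(C)C)CCC2(OC)C=C1C(C)(C)C=C
F6 | step 2 | methyl 3-[4-(butanoyloxy)-3-(2-methylbut-3-en-2-yl)phenyl]propanoate | CCCC(=O)Oc1ccc(CCC(=O)OC)cc1C(C)(C)C=C
F7 | step 6 | benzene-1,2-diol | Oc1ccccc1O
F8 | step 6 | 1,2-bis(prop-2-enyloxy)benzene | C=CCOc1ccccc1OCC=C
F9 | step 6 | 3,6-di(prop-2-enyl)benzene-1,2-diol | Oc1c(CC=C)ccc(CC=C)c1O
F10 | step 6 | 1,4-di(prop-2-enyl)-2,3-bis(SEM-oxy)benzene | C=CCc1ccc(CC=C)c(OCOCC[Si](C)(C)C)c1OCOCC[Si](C)(C)C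
F11 | step 16 | (2S)-2-[2,5-bis(3-methylbut-2-enyl)-3,4-bis(trimethylsilyloxy)phenyl]-6-(2-methylbut-3-en-2-yl)-7-(trimethylsilyloxy)chroman | C=CC(C)(C)c1cc2c(cc1O[Si](C)(C)C)O[C@H](c1cc(CC=C(C)C)c(O[Si](C)(C)C)c(O[Si](C)(C)C)c1CC=C(C)C)CC2
A1 | alternative 1 | (S)-2-(3,4-dihydroxyphenyl)-7-(3-methylbut-2-enyloxy)chroman | CC(C)=CCOc1ccc2c(c1)O[C@H](c1ccc(O)c(O)c1)CC2
A2 | alternative 2 | 4-[(3S)-3-Ar-3-(tert-butyldimethylsilyloxy)propyl]-6-(2-methylbut-3-en-2-yl)cyclohexane-1,3-dione | O=C1CC(=O)C(C(C)(C)C=C)CC1CC[C@H](O[Si](C)(C)C(C)(C)C)c1cc(CC=C(C)C)c(OCOCC[Si](C)(C)C)c(OCOCC[Si](C)(C)C)c1CC=C(C)C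
A3 | alternative 3 | (S)-7-(3-methylbut-2-enyloxy)-2-Ar-chroman | CC(C)=CCOc1ccc2c(c1)O[C@H](c1cc(CC=C(C)C)c(OCOCC[Si](C)(C)C)c(OCOCC[Si](C)(C)C)c1CC=C(C)C)CC2
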